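The easy step comes first: gas J feeds dissolved D, and E takes up D on catalyst Q to give Z.

E 0.50 M; J 66 mM (held); Q 2.5 mM; L 7.1 mM; time 4.0 d

    J ⇌ D, rate k1*(csat - [D]) (k1 = 0.754 min⁻¹, csat = 66 mM)
    E + D + Q ⇌ Q + Z (K2 = 25.8 M⁻¹, k2 = 9.73 M⁻² min⁻¹)
    2 Q ⇌ Q2, settled at all times (K3 = 11000 M⁻¹)
    Q + L ⇌ Q.L (K4 = 62.6 M⁻¹, k4 = 18.4 M⁻¹ min⁻¹)

- how much Z there is at 4.0 d, in percent of the E charged
- concentration of D in solution at 4.0 d, in percent of saturation

- a step written with two of one species runs at k times the square of its concentration and takes two of it each time
- at the start none of D is dissolved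
- run time (flask): 4.0 d

Transfer can deliver 0.0498 M min⁻¹ into an empty solution. The Z-forming step takes 8.03 × 10⁻⁴ M min⁻¹ even with the whole charge of Q free, so I hold [D] at saturation.

Q is the reagent charged in the smaller amount, so I write its balance: Q, Q.L and Q2, counted as a pair of Q, add up to the charge. Q2 is kept at balance by the scheme. L has a forward half-life of 0.25 h at the charged concentrations, short against 4.0 d, so I put Q.L at balance too.

With [D] and free Q steady, the Z-forming step is pseudo-first-order in E. Z approaches a share of 63.0%, and the rate grows with free Q.

For a bound from above I keep Q2 alone in the balance. Free Q is then 0.337 mM and y is 54.3%. For a bound from below I put that ceiling into the Q2 term and L at its charge. Free Q is then 0.282 mM and y is 51.0%.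

Solving the balance exactly, with L at its charge, gives free Q, the unbound monomer that turns the reaction over: 0.306 mM. The rate is then 3.12 × 10⁻⁴ min⁻¹, so I commit to y of 52.5%. For sat I give a floor, 99.8%, reckoned for the start of the run, with E at its charge and the way back not counted.

The forecast says 52.5% and >99.9%, holding of Q2 and Q.L “so both sit at balance”. Its y lies inside my bracket.

The flask gives 52.5% and >99.9%.

At 4.00 d this flask holds Q at 12.2% of the catalyst charged and Q2 at 82.4%, with E at 47.5% and Z still short of the 63.0% it reads at 40.0 d. The neighbour charged with 0.0063 M of Q gets the same balance. Its free Q is 0.503 mM, so the charge rises 2.52-fold and free Q 1.64-fold. That gives y of 59.7%. In that neighbour, Q stands at 7.99% of its charge and Z reads 59.7%.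

The constants are invented; what happens was integrated by code.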